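**Retrosynthetic overview**

- The strategy rests on the 2,3-dihydro-4H-pyran-4-one ring (O1, C2–C6): the C2 carbinol carbon and the C4 carbonyl flank the C3 methylene, so C2–C3 with the ring oxygen is a terminal (R)-epoxide and C4 an acyl anion.
- The only ring is closed last: the O1–C6 bond and the C5=C6 double bond come from acid cyclodehydration of a δ-hydroxy β-diketone whose C4 is held as a dithiane and C6 as a dioxolane.
- The C3–C4 bond comes from a 2-lithio-1,3-dithiane that already carries C5, masked C6 and the methyl group, which opens the (R)-epoxide at its CH2.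
- The epoxide comes from oleyl alcohol (Z-alkene and C18 chain) and (R)-epichlorohydrin (C2, C3 and the stereocentre); the dithiane comes from 4,4-dimethoxybutan-2-one, propane-1,3-dithiol and ethylene glycol.

Key step: step 6

Remark: oleyl alcohol of high (9Z) isomeric purity is assumed, because saturated or E-configured homologues in technical grades would be carried through every step.

**Route**

Step 1
Reactants: 1 oleyl alcohol, (9Z)-octadec-9-en-1-ol
Product: 2 oleyl bromide, (9Z)-1-bromooctadec-9-ene
Conditions: CBr4, PPh3, CH2Cl2, 0 °C → rt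
Reagents that add atoms: carbon tetrabromide, BrC(Br)(Br)Br
Why: Appel reaction: the alkoxyphosphonium ion formed from the primary alcohol is displaced by bromide in an SN2 step under neutral conditions that leave the Z-alkene untouched.

Step 2
Reactants: 2 oleyl bromide; 3 (R)-epichlorohydrin, (2R)-2-(chloromethyl)oxirane
Product: 5 (2R,12Z)-1-chlorohenicos-12-en-2-ol, via oleylmagnesium bromide 4 (not isolated)
Conditions: Mg, THF, reflux; then added to 3, CuBr·SMe2 (5 mol %), THF, −40 → 0 °C; then H2O
Reagents that add atoms: none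
Why: Copper-catalysed Grignard opening of a terminal epoxide: under catalysis by monovalent copper the alkylmagnesium reagent 4 attacks the unsubstituted oxirane carbon of 3 faster than it displaces chloride, so the carbinol carbon is not a reacting atom and its configuration is carried over from 3.

Step 3
Reactants: 5 (2R,12Z)-1-chlorohenicos-12-en-2-ol
Product: 6 (2R)-2-[(10Z)-nonadec-10-en-1-yl]oxirane
Conditions: powdered NaOH, Et2O, rt
Reagents that add atoms: none
Why: Intramolecular Williamson etherification (3-exo-tet): the alkoxide displaces the adjacent primary chloride, and since the stereocentre only carries the nucleophilic oxygen its (R) configuration is kept.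

Step 4
Reactants: 7 4,4-dimethoxybutan-2-one; 8 propane-1,3-dithiol
Product: 9 1-(1,3-dithian-2-yl)propan-2-one
Conditions: BF3·OEt2 (0.3 equiv), CH2Cl2, −20 → 0 °C
Reagents that add atoms: none
Why: Lewis-acid transthioacetalisation: the dimethyl acetal ionises to an oxocarbenium ion far more readily than the ketone is activated, so one equivalent of dithiol should be taken up at the acetal carbon only.

Step 5
Reactants: 9 1-(1,3-dithian-2-yl)propan-2-one
Product: 10 2-[(2-methyl-1,3-dioxolan-2-yl)methyl]-1,3-dithiane
Conditions: HOCH2CH2OH, p-TsOH·H2O (cat.), PhH, reflux, Dean–Stark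
Reagents that add atoms: ethylene glycol, OCCO
Why: Acid-catalysed ketalisation driven by azeotropic removal of water, to which the dithiane is inert; the dioxolane removes the enolisable, electrophilic ketone that would quench a dithiane anion.

Step 6
Reactants: 10 2-[(2-methyl-1,3-dioxolan-2-yl)methyl]-1,3-dithiane; 6 (2R)-2-[(10Z)-nonadec-10-en-1-yl]oxirane
Product: 12 (2R,12Z)-1-{2-[(2-methyl-1,3-dioxolan-2-yl)methyl]-1,3-dithian-2-yl}henicos-12-en-2-ol, via lithiated dithiane 11 (not isolated)
Conditions: t-BuLi, THF/HMPA (10:1), −78 °C, 10 min; then 6, −78 → −30 °C; then H2O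
Reagents that add atoms: none
Why: t-BuLi in THF/HMPA removes the C2 proton of dithiane 10 at −78 °C to give the sulfur-stabilised carbanion 11, an acyl anion equivalent for C4, which attacks the unsubstituted CH2 of oxirane 6 in an SN2 ring opening driven by release of epoxide strain, forming the C3–C4 bond and the C2 lithium alkoxide. The closest known reaction type is the Corey–Seebach alkylation of 2-lithio-2-alkyl-1,3-dithianes with terminal epoxides. No ring is closed and no new stereocentre is formed; the C2 carbinol carbon is not a reacting atom, so the (R) configuration bought with 3 is carried into 12 unchanged. The step needs regioselective attack at the terminal epoxide carbon, which the steric difference between the CH2 and the chain-bearing CH secures, and it needs the carbanion to survive without β-elimination of a ketal oxygen, which fast metalation and coupling below −30 °C should secure. The isolated Z-alkene is inert to the carbanion, and C4 and C6 stay masked at the ketone oxidation level, so no later redox step is needed.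

Step 7
Reactants: 12 (2R,12Z)-1-{2-[(2-methyl-1,3-dioxolan-2-yl)methyl]-1,3-dithian-2-yl}henicos-12-en-2-ol
Product: 13 (4R,14Z)-4-hydroxy-1-(2-methyl-1,3-dioxolan-2-yl)tricos-14-en-2-one
Conditions: MeI (excess), CaCO3, MeCN/H2O (9:1), 40 °C
Reagents that add atoms: water, O
Why: Alkylative dithiane hydrolysis: S-methylation makes sulfur a leaving group and water traps the thionium ion, while CaCO3 takes up the HI so that the β-hydroxy ketone, the dioxolane and the Z-alkene (which an oxidative or mercury-based unmasking would endanger) are spared.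

Step 8
Reactants: 13 (4R,14Z)-4-hydroxy-1-(2-methyl-1,3-dioxolan-2-yl)tricos-14-en-2-one
Product: 16 (2R)-6-methyl-2-[(10Z)-nonadec-10-en-1-yl]-2,3-dihydro-4H-pyran-4-one (target), via hydroxy diketone 14 (not isolated), via cyclic hemiketal 15 (not isolated)
Conditions: p-TsOH·H2O (0.2 equiv), THF/H2O (20:1), rt → 40 °C
Reagents that add atoms: none
Why: Acid hydrolysis of the dioxolane frees the C6 ketone of δ-hydroxy β-diketone 14, the C2 hydroxyl adds to it (6-exo-trig hemiketalisation to 15) and loss of water into conjugation with the C4 carbonyl gives the vinylogous ester, a known cyclodehydration route to 2,3-dihydro-4H-pyran-4-ones in which the C2–O bond is never broken, so (R) is retained.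

**Compound list**

1 | oleyl alcohol, (9Z)-octadec-9-en-1-ol | CCCCCCCC/C=C\CCCCCCCCO | starting material
2 | oleyl bromide, (9Z)-1-bromooctadec-9-ene | CCCCCCCC/C=C\CCCCCCCCBr | intermediate
3 | (R)-epichlorohydrin, (2R)-2-(chloromethyl)oxirane | ClC[C@H]1CO1 | starting material
4 | oleylmagnesium bromide, (9Z)-octadec-9-en-1-ylmagnesium bromide (not isolated) | CCCCCCCC/C=C\CCCCCCCC[Mg]Br | intermediate
5 | (2R,12Z)-1-chlorohenicos-12-en-2-ol | CCCCCCCC/C=C\CCCCCCCCC[C@@H](O)CCl | intermediate
6 | (2R)-2-[(10Z)-nonadec-10-en-1-yl]oxirane | CCCCCCCC/C=C\CCCCCCCCC[C@@H]1CO1 | intermediate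
7 | 4,4-dimethoxybutan-2-one | CC(=O)CC(OC)OC | starting material
8 | propane-1,3-dithiol | SCCCS | starting material
9 | 1-(1,3-dithian-2-yl)propan-2-one | CC(=O)CC1SCCCS1 | intermediate
10 | 2-[(2-methyl-1,3-dioxolan-2-yl)methyl]-1,3-dithiane | CC1(CC2SCCCS2)OCCO1 | intermediate
11 | 2-lithio-2-[(2-methyl-1,3-dioxolan-2-yl)methyl]-1,3-dithiane (not isolated) | CC1(CC2([Li])SCCCS2)OCCO1 | intermediate
12 | (2R,12Z)-1-{2-[(2-methyl-1,3-dioxolan-2-yl)methyl]-1,3-dithian-2-yl}henicos-12-en-2-ol | CCCCCCCC/C=C\CCCCCCCCC[C@@H](O)CC1(CC2(C)OCCO2)SCCCS1 | intermediate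
13 | (4R,14Z)-4-hydroxy-1-(2-methyl-1,3-dioxolan-2-yl)tricos-14-en-2-one | CCCCCCCC/C=C\CCCCCCCCC[C@@H](O)CC(=O)CC1(C)OCCO1 | intermediate
14 | (6R,16Z)-6-hydroxypentacos-16-ene-2,4-dione (not isolated) | CCCCCCCC/C=C\CCCCCCCCC[C@@H](O)CC(=O)CC(C)=O | intermediate
15 | (6R)-2-hydroxy-2-methyl-6-[(10Z)-nonadec-10-en-1-yl]oxan-4-one, configuration at C2 not defined (not isolated) | CCCCCCCC/C=C\CCCCCCCCC[C@@H]1CC(=O)CC(C)(O)O1 | intermediate
16 | (2R)-6-methyl-2-[(10Z)-nonadec-10-en-1-yl]-2,3-dihydro-4H-pyran-4-one | CCCCCCCC/C=C\CCCCCCCCC[C@@H]1CC(=O)C=C(C)O1 | target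

**Summary**

Total step count: 8. Longest linear sequence: 6 steps (steps 1, 2, 3, 6, 7, 8, from oleyl alcohol); the dithiane branch (steps 4, 5) joins at step 6.

Steps most likely to fail:

1. Step 6. The lithiated dithiane may expel a dioxolane oxygen by β-elimination, or metalation may be incomplete, so that the carbanion is consumed before it meets the epoxide. The fallback sets out from 6 and comes back at 14, and it generates the C4 carbanion by silyl migration instead of deprotonation. 2-(tert-Butyldimethylsilyl)-1,3-dithiane is lithiated (t-BuLi, Et2O, −78 → −45 °C) and opens 6 at its CH2 to give lithium (2R,12Z)-1-[2-(tert-butyldimethylsilyl)-1,3-dithian-2-yl]henicos-12-en-2-olate F1. Addition of HMPA and racemic methyloxirane triggers a 1,4-Brook rearrangement to 2-lithio-2-[(2R,12Z)-2-(tert-butyldimethylsilyloxy)henicos-12-en-1-yl]-1,3-dithiane F2, which is born at −78 °C in the presence of its electrophile and should open it at once to give 1-{2-[(2R,12Z)-2-(tert-butyldimethylsilyloxy)henicos-12-en-1-yl]-1,3-dithian-2-yl}propan-2-ol F3 (both epimers at the propanol carbon). Parikh–Doering oxidation (SO3·pyridine, DMSO, i-Pr2NEt, CH2Cl2, 0 °C) should give 1-{2-[(2R,12Z)-2-(tert-butyldimethylsilyloxy)henicos-12-en-1-yl]-1,3-dithian-2-yl}propan-2-one F4. MeI and CaCO3 in aqueous MeCN should then give (6R,16Z)-6-(tert-butyldimethylsilyloxy)pentacos-16-ene-2,4-dione F5, and aqueous HF in MeCN removes the silyl ether to give 14, which closes to 16 in the same acidic medium or under the conditions of step 8. This is the known three-component coupling of a 2-silyl-1,3-dithiane with two epoxides.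

2. Step 7. S-Methylation at the fully substituted dithiane carbon may be slow, and on long exposure the liberated β-hydroxy ketone may dehydrate or undergo retro-aldol cleavage while the dioxolane is lost unevenly. The fallback sets out from 12 and comes back at 16, and it closes the ring before C4 is unmasked. Camphorsulfonic acid (cat.) in MeOH at rt exchanges the dioxolane for a cyclic ketal in which the C2 hydroxyl has captured C6, giving (10R)-8-methoxy-8-methyl-10-[(10Z)-nonadec-10-en-1-yl]-9-oxa-1,5-dithiaspiro[5.5]undecane F6. Dithiane removal (MeI, CaCO3, MeCN/H2O) on this substrate, which has neither a free hydroxyl nor a dioxolane, should give (6R)-2-methoxy-2-methyl-6-[(10Z)-nonadec-10-en-1-yl]oxan-4-one F7. p-TsOH·H2O (cat.) in PhH at 40 °C then eliminates methanol into conjugation with the C4 carbonyl to give 16. The free β-hydroxy ketone never exists in this order of events, and step 8 is bypassed as well.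

3. Step 4. Chemoselectivity may be lost: the ketone may be thioketalised along with the acetal, or the acetal may lose methanol to the methoxy enone, which oligomerises under the Lewis acid. The fallback sets out from 8 and comes back at 9, and it replaces acetal exchange by conjugate addition. Propane-1,3-dithiol 8 is added to but-3-yn-2-one (NaOMe cat., MeOH/CH2Cl2, −10 °C → rt). The first thia-Michael addition gives 4-[(3-sulfanylpropyl)sulfanyl]but-3-en-2-one F8, which is not isolated, and the second, intramolecular addition closes the dithiane to 9. No acid and no acetal are involved.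

**Further compounds**

F1 | step 6 | lithium (2R,12Z)-1-[2-(tert-butyldimethylsilyl)-1,3-dithian-2-yl]henicos-12-en-2-olate | CCCCCCCC/C=C\CCCCCCCCC[C@@H](O[Li])CC1([Si](C)(C)C(C)(C)C)SCCCS1
F2 | step 6 | 2-lithio-2-[(2R,12Z)-2-(tert-butyldimethylsilyloxy)henicos-12-en-1-yl]-1,3-dithiane | CCCCCCCC/C=C\CCCCCCCCC[C@@H](O[Si](C)(C)C(C)(C)C)CC1([Li])SCCCS1
F3 | step 6 | 1-{2-[(2R,12Z)-2-(tert-butyldimethylsilyloxy)henicos-12-en-1-yl]-1,3-dithian-2-yl}propan-2-ol | CCCCCCCC/C=C\CCCCCCCCC[C@@H](O[Si](C)(C)C(C)(C)C)CC1(CC(C)O)SCCCS1
F4 | step 6 | 1-{2-[(2R,12Z)-2-(tert-butyldimethylsilyloxy)henicos-12-en-1-yl]-1,3-dithian-2-yl}propan-2-one | CCCCCCCC/C=C\CCCCCCCCC[C@@H](O[Si](C)(C)C(C)(C)C)CC1(CC(C)=O)SCCCS1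
F5 | step 6 | (6R,16Z)-6-(tert-butyldimethylsilyloxy)pentacos-16-ene-2,4-dione | CCCCCCCC/C=C\CCCCCCCCC[C@@H](O[Si](C)(C)C(C)(C)C)CC(=O)CC(C)=O
F6 | step 7 | (10R)-8-methoxy-8-methyl-10-[(10Z)-nonadec-10-en-1-yl]-9-oxa-1,5-dithiaspiro[5.5]undecane | CCCCCCCC/C=C\CCCCCCCCC[C@@H]1CC2(CC(C)(OC)O1)SCCCS2
F7 | step 7 | (6R)-2-methoxy-2-methyl-6-[(10Z)-nonadec-10-en-1-yl]oxan-4-one | CCCCCCCC/C=C\CCCCCCCCC[C@@H]1CC(=O)CC(C)(OC)O1
F8 | step 4 | 4-[(3-sulfanylpropyl)sulfanyl]but-3-en-2-one | CC(=O)C=CSCCCS
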